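**Retrosynthetic overview**
- The strategy rests on ring B of the naphthalene, where C1 (4-hydroxy-2-methoxyphenyl), C2 (vanillyl CH2), C3 (OH) and C4 (H) stand in a row. C1 and C4 are read as the termini of an o-quinoid lactone diene, and C2–C3 as a polarised O–C≡C–CH2Ar unit.
- Cutting C1–C2 and C3–C4, with CO2 put back across C1 and C4, gives two fragments. One is a 1-aryl-2-benzopyran-3-one that already holds ring A (C5 OMe, C6 OBn, C7 OMe); the other is a 3-aryl-1-(triisopropylsiloxy)propyne.
- The pyranone comes from a 2-aroylphenylacetic acid: syringaldehyde benzyl ether, 2-bromination, aryl Grignard addition and oxidation, palladium coupling with a zinc acetate enolate, saponification, then Ac2O.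
- The siloxyalkyne comes from O-benzylvanillyl alcohol by bromide formation, copper-catalysed alkynylation and oxidation of the lithium acetylide to the ynolate. This is preferred to an ester-to-ynolate homologation of a homovanillate, whose acidic benzylic protons invite enolisation.
- Ring order: ring A and the two pendant aryl rings are bought in, the pyranone ring is closed in step 8, and ring B is closed in step 13. Fluoride and hydrogenolysis finish the route.

Key step: step 13

Assumption: the target SMILES has no stereodescriptor, so the hindered C1–aryl axis is made without control and the target has no stereocentre to set.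

**Step 1**
Reactants: 1 syringaldehyde
Product: 2 4-benzyloxy-3,5-dimethoxybenzaldehyde
Conditions: BnBr, K2CO3, DMF, 60 °C
Reagents that add atoms: benzyl bromide, BrCc1ccccc1
Why: Williamson ether synthesis, in which the phenoxide is alkylated by benzyl bromide and the aldehyde is inert to K2CO3.

**Step 2**
Reactants: 2 4-benzyloxy-3,5-dimethoxybenzaldehyde
Product: 3 4-benzyloxy-2-bromo-3,5-dimethoxybenzaldehyde
Conditions: NBS (1.0 equiv), MeCN, rt, dark
Reagents that add atoms: N-bromosuccinimide, O=C1CCC(=O)N1Br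
Why: Electrophilic aromatic bromination; C2 and C6 are equivalent, each ortho to one methoxy group and para to the other, and the trialkoxy ring is far more reactive than the benzyl phenyl ring, so one monobromide should form.

**Step 3**
Reactants: 4 4-bromo-3-methoxyphenol
Product: 5 4-benzyloxy-1-bromo-2-methoxybenzene
Conditions: BnBr, K2CO3, acetone, reflux
Reagents that add atoms: benzyl bromide, BrCc1ccccc1
Why: Williamson ether synthesis that masks the only acidic proton before the metalation in step 4.

**Step 4**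
Reactants: 5 4-benzyloxy-1-bromo-2-methoxybenzene; 3 4-benzyloxy-2-bromo-3,5-dimethoxybenzaldehyde
Product: 7 (4-benzyloxy-2-bromo-3,5-dimethoxyphenyl)(4-benzyloxy-2-methoxyphenyl)methanol (racemic), via aryl Grignard reagent 6 (not isolated)
Conditions: Mg turnings, I2 (cat.), THF, reflux; then 3, THF, 0 °C to rt; aqueous work-up
Reagents that add atoms: none
Why: Grignard addition to an aldehyde, which is much faster than halogen–magnesium exchange at the aryl bromide of 3; the carbinol centre forms as a racemate and is erased in step 5.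

**Step 5**
Reactants: 7 (4-benzyloxy-2-bromo-3,5-dimethoxyphenyl)(4-benzyloxy-2-methoxyphenyl)methanol
Product: 8 (4-benzyloxy-2-bromo-3,5-dimethoxyphenyl)(4-benzyloxy-2-methoxyphenyl)methanone
Conditions: Dess–Martin periodinane, CH2Cl2, 0 °C to rt
Reagents that add atoms: none
Why: Dess–Martin oxidation of a doubly benzylic secondary alcohol under near-neutral conditions that leave the aryl bromide and the benzyl ethers untouched.

**Step 6**
Reactants: 8 (4-benzyloxy-2-bromo-3,5-dimethoxyphenyl)(4-benzyloxy-2-methoxyphenyl)methanone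
Product: 9 ethyl 2-[3-benzyloxy-6-(4-benzyloxy-2-methoxybenzoyl)-2,4-dimethoxyphenyl]acetate
Conditions: BrZnCH2CO2Et (2 equiv), Pd2(dba)3 (2.5 mol%), XPhos (10 mol%), THF, 60 °C
Reagents that add atoms: (2-ethoxy-2-oxoethyl)zinc bromide, CCOC(=O)C[Zn]Br
Why: Negishi-type palladium-catalysed coupling of a Reformatsky reagent with an aryl bromide; the ortho aroyl group speeds oxidative addition, the small zinc enolate fits the di-ortho-substituted site better than a malonate, and the hindered, donor-rich, non-enolisable diaryl ketone should resist Reformatsky addition.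

**Step 7**
Reactants: 9 ethyl 2-[3-benzyloxy-6-(4-benzyloxy-2-methoxybenzoyl)-2,4-dimethoxyphenyl]acetate
Product: 10 2-[3-benzyloxy-6-(4-benzyloxy-2-methoxybenzoyl)-2,4-dimethoxyphenyl]acetic acid
Conditions: LiOH, THF–MeOH–H2O, rt; then 1 M HCl
Reagents that add atoms: lithium hydroxide, [Li+].[OH-]
Why: Ester saponification; the ketone cannot enolise and the aryl ethers are stable to aqueous base.

**Step 8**
Reactants: 10 2-[3-benzyloxy-6-(4-benzyloxy-2-methoxybenzoyl)-2,4-dimethoxyphenyl]acetic acid
Product: 12 6-benzyloxy-1-(4-benzyloxy-2-methoxyphenyl)-5,7-dimethoxy-2-benzopyran-3-one, via mixed acetic anhydride 11 (not isolated)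
Conditions: Ac2O, 120 °C, short heating under N2; evaporate, azeotrope with toluene, crystallise, use promptly
Reagents that add atoms: none
Why: Cyclodehydration of a 2-aroylphenylacetic acid with acetic anhydride, the standard entry to 1-aryl-2-benzopyran-3-ones; the ketone oxygen closes onto the activated acyl carbon, loss of a C4 proton gives the o-quinoid lactone, and the 1-aryl and alkoxy groups should stabilise it enough for isolation free of acetic acid.

**Step 9**
Reactants: 13 4-benzyloxy-3-methoxybenzyl alcohol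
Product: 14 1-benzyloxy-4-(bromomethyl)-2-methoxybenzene
Conditions: PBr3 (0.4 equiv), Et2O, 0 °C; used crude
Reagents that add atoms: phosphorus tribromide, BrP(Br)Br
Why: Bromide displaces the activated phosphite ester of a benzylic alcohol, cold enough to spare the benzyl aryl ether.

**Step 10**
Reactants: 14 1-benzyloxy-4-(bromomethyl)-2-methoxybenzene
Product: 15 [3-(4-benzyloxy-3-methoxyphenyl)prop-1-yn-1-yl]trimethylsilane
Conditions: Me3SiC≡CH, EtMgBr, THF, 0 °C to rt; then CuBr (10 mol%), 14, THF, reflux
Reagents that add atoms: ethynyltrimethylsilane, C#C[Si](C)(C)C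
Why: Copper-catalysed cross-coupling of an alkynyl Grignard reagent with a benzylic bromide; the silyl cap prevents double benzylation and alkyne-to-allene isomerisation.

**Step 11**
Reactants: 15 [3-(4-benzyloxy-3-methoxyphenyl)prop-1-yn-1-yl]trimethylsilane
Product: 16 1-benzyloxy-2-methoxy-4-(prop-2-yn-1-yl)benzene
Conditions: K2CO3 (0.2 equiv), MeOH–THF, rt, short reaction time
Reagents that add atoms: none
Why: Methoxide-induced protiodesilylation of an alkynylsilane; the weak base and short contact time should keep the skipped aryl–alkyne from isomerising.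

**Step 12**
Reactants: 16 1-benzyloxy-2-methoxy-4-(prop-2-yn-1-yl)benzene
Product: 19 3-(4-benzyloxy-3-methoxyphenyl)-1-(triisopropylsiloxy)prop-1-yne, via lithium acetylide 17 (not isolated), via lithium ynolate 18 (not isolated)
Conditions: n-BuLi (1.0 equiv), THF, −78 °C; t-BuOOLi [t-BuOOH + LiN(SiMe3)2, THF, −78 °C], −78 to 0 °C; TIPSOTf, −78 to 0 °C; Et3N-deactivated silica
Reagents that add atoms: tert-butyl hydroperoxide, CC(C)(C)OO; triisopropylsilyl trifluoromethanesulfonate, CC(C)[Si](OS(=O)(=O)C(F)(F)F)(C(C)C)C(C)C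
Why: Oxidation of a lithium acetylide by lithium tert-butyl peroxide to the ynolate, followed by O-silylation with a hard, bulky silyl triflate, is the standard route from terminal alkynes to 1-siloxyalkynes; one equivalent of n-BuLi at −78 °C should remove only the acetylenic proton.

**Step 13**
Reactants: 12 6-benzyloxy-1-(4-benzyloxy-2-methoxyphenyl)-5,7-dimethoxy-2-benzopyran-3-one; 19 3-(4-benzyloxy-3-methoxyphenyl)-1-(triisopropylsiloxy)prop-1-yne
Product: 21 6-benzyloxy-1-(4-benzyloxy-2-methoxyphenyl)-2-(4-benzyloxy-3-methoxybenzyl)-5,7-dimethoxy-3-(triisopropylsiloxy)naphthalene, via bridged lactone 20 (not isolated)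
Conditions: 19 (1.5 equiv), dry degassed toluene, reflux (110 °C), N2
Reagents that add atoms: none
Why: Proposed new method: the benzyl-bearing carbon of 19, the nucleophilic end of the O–C≡C unit, should attack C1 of 12, the electrophilic diene terminus beside the ring oxygen (2-benzopyrylium-3-olate character), while the developing silyl ketenium carbon is captured by C4, the enolate-like terminus alpha to the lactone carbonyl, in a concerted but strongly asynchronous inverse-demand [4+2] cycloaddition that forms C1–C2 and C3–C4. Bridged lactone 20 then expels CO2 by retro-Diels–Alder reaction, which returns ring A to a benzenoid state, makes ring B aromatic and renders the sequence irreversible. The closest known reaction types are the thermal cycloaddition and CO2 extrusion of 1-aryl-2-benzopyran-3-ones with acetylenic esters, the same sequence of 2-pyranones with ynamines and alkoxyalkynes, and the formal [4+2] addition of siloxyalkynes to phthalazines with loss of N2. Ring B closes in intermolecular [4+2] mode, with four carbons (C1, C8a, C4a, C4) from the diene and two (C2, C3) from the alkyne. The two bridgehead centres of 20 form as a racemate fixed by the bicyclic frame and vanish with CO2, so no stereocentre has to be controlled. The step needs regioselectivity (benzyl carbon to C1, oxygenated carbon to C4), which the matched polarity of lactone diene and ynol ether should secure, and chemoselectivity against acid-induced ketene chemistry of 19, which the use of isolated, acetic-acid-free 12 in dry toluene should secure.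

**Step 14**
Reactants: 21 6-benzyloxy-1-(4-benzyloxy-2-methoxyphenyl)-2-(4-benzyloxy-3-methoxybenzyl)-5,7-dimethoxy-3-(triisopropylsiloxy)naphthalene
Product: 22 6-benzyloxy-1-(4-benzyloxy-2-methoxyphenyl)-2-(4-benzyloxy-3-methoxybenzyl)-5,7-dimethoxynaphthalen-3-ol
Conditions: TBAF (1.2 equiv), AcOH (1.2 equiv), THF, 0 °C
Reagents that add atoms: none
Why: Fluoride-induced cleavage of an aryl silyl ether; the acetic acid buffer keeps the electron-rich naphthoxide from air oxidation.

**Step 15**
Reactants: 22 6-benzyloxy-1-(4-benzyloxy-2-methoxyphenyl)-2-(4-benzyloxy-3-methoxybenzyl)-5,7-dimethoxynaphthalen-3-ol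
Product: 23 1-(4-hydroxy-2-methoxyphenyl)-2-(4-hydroxy-3-methoxybenzyl)-5,7-dimethoxynaphthalene-3,6-diol (CNP0000246.0)
Conditions: H2 (1 atm), 10% Pd/C, EtOAc–MeOH, rt; work-up under N2
Reagents that add atoms: none
Why: Catalytic hydrogenolysis of three benzyl aryl ethers; the diarylmethane CH2, the methyl ethers and the naphthalene core are inert at 1 atm and rt.

**Compound list**
1 | syringaldehyde | COc1cc(C=O)cc(OC)c1O | starting material
2 | 4-benzyloxy-3,5-dimethoxybenzaldehyde | COc1cc(C=O)cc(OC)c1OCc1ccccc1 | intermediate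
3 | 4-benzyloxy-2-bromo-3,5-dimethoxybenzaldehyde | O=Cc1cc(OC)c(OCc2ccccc2)c(OC)c1Br | intermediate
4 | 4-bromo-3-methoxyphenol | COc1cc(O)ccc1Br | starting material
5 | 4-benzyloxy-1-bromo-2-methoxybenzene | COc1cc(OCc2ccccc2)ccc1Br | intermediate
6 | (4-benzyloxy-2-methoxyphenyl)magnesium bromide | COc1cc(OCc2ccccc2)ccc1[Mg]Br | intermediate
7 | (4-benzyloxy-2-bromo-3,5-dimethoxyphenyl)(4-benzyloxy-2-methoxyphenyl)methanol, racemic | OC(c1cc(OC)c(OCc2ccccc2)c(OC)c1Br)c1ccc(OCc2ccccc2)cc1OC | intermediate
8 | (4-benzyloxy-2-bromo-3,5-dimethoxyphenyl)(4-benzyloxy-2-methoxyphenyl)methanone | O=C(c1cc(OC)c(OCc2ccccc2)c(OC)c1Br)c1ccc(OCc2ccccc2)cc1OC | intermediate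
9 | ethyl 2-[3-benzyloxy-6-(4-benzyloxy-2-methoxybenzoyl)-2,4-dimethoxyphenyl]acetate | CCOC(=O)Cc1c(OC)c(OCc2ccccc2)c(OC)cc1C(=O)c1ccc(OCc2ccccc2)cc1OC | intermediate
10 | 2-[3-benzyloxy-6-(4-benzyloxy-2-methoxybenzoyl)-2,4-dimethoxyphenyl]acetic acid | OC(=O)Cc1c(OC)c(OCc2ccccc2)c(OC)cc1C(=O)c1ccc(OCc2ccccc2)cc1OC | intermediate
11 | mixed anhydride of 10 with acetic acid | CC(=O)OC(=O)Cc1c(OC)c(OCc2ccccc2)c(OC)cc1C(=O)c1ccc(OCc2ccccc2)cc1OC | intermediate
12 | 6-benzyloxy-1-(4-benzyloxy-2-methoxyphenyl)-5,7-dimethoxy-2-benzopyran-3-one | O=C1C=C2C(OC)=C(OCc3ccccc3)C(OC)=CC2=C(c2ccc(OCc3ccccc3)cc2OC)O1 | intermediate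
13 | 4-benzyloxy-3-methoxybenzyl alcohol | COc1cc(CO)ccc1OCc1ccccc1 | starting material
14 | 1-benzyloxy-4-(bromomethyl)-2-methoxybenzene | COc1cc(CBr)ccc1OCc1ccccc1 | intermediate
15 | [3-(4-benzyloxy-3-methoxyphenyl)prop-1-yn-1-yl]trimethylsilane | COc1cc(CC#C[Si](C)(C)C)ccc1OCc1ccccc1 | intermediate
16 | 1-benzyloxy-2-methoxy-4-(prop-2-yn-1-yl)benzene | COc1cc(CC#C)ccc1OCc1ccccc1 | intermediate
17 | lithium acetylide of 16 | COc1cc(CC#C[Li])ccc1OCc1ccccc1 | intermediate
18 | lithium 3-(4-benzyloxy-3-methoxyphenyl)prop-1-yn-1-olate | [Li]OC#CCc1ccc(OCc2ccccc2)c(OC)c1 | intermediate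
19 | 3-(4-benzyloxy-3-methoxyphenyl)-1-(triisopropylsiloxy)prop-1-yne | CC(C)[Si](OC#CCc1ccc(OCc2ccccc2)c(OC)c1)(C(C)C)C(C)C | intermediate
20 | bridged lactone: 1,4-dihydronaphthalene with an O–C(=O) bridge from C1 (O) to C4 (C=O), C1 aryl, C2 benzyl, C3 OTIPS; racemic, bridgeheads fixed by the bicycle | O=C1OC2(c3ccc(OCc4ccccc4)cc3OC)C(Cc3ccc(OCc4ccccc4)c(OC)c3)=C(O[Si](C(C)C)(C(C)C)C(C)C)C1c1c(OC)c(OCc3ccccc3)c(OC)cc12 | intermediate
21 | 6-benzyloxy-1-(4-benzyloxy-2-methoxyphenyl)-2-(4-benzyloxy-3-methoxybenzyl)-5,7-dimethoxy-3-(triisopropylsiloxy)naphthalene | COc1cc(Cc2c(O[Si](C(C)C)(C(C)C)C(C)C)cc3c(OC)c(OCc4ccccc4)c(OC)cc3c2-c2ccc(OCc3ccccc3)cc2OC)ccc1OCc1ccccc1 | intermediate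
22 | 6-benzyloxy-1-(4-benzyloxy-2-methoxyphenyl)-2-(4-benzyloxy-3-methoxybenzyl)-5,7-dimethoxynaphthalen-3-ol | COc1cc(Cc2c(O)cc3c(OC)c(OCc4ccccc4)c(OC)cc3c2-c2ccc(OCc3ccccc3)cc2OC)ccc1OCc1ccccc1 | intermediate
23 | 1-(4-hydroxy-2-methoxyphenyl)-2-(4-hydroxy-3-methoxybenzyl)-5,7-dimethoxynaphthalene-3,6-diol | COc1cc(Cc2c(O)cc3c(OC)c(O)c(OC)cc3c2-c2ccc(O)cc2OC)ccc1O | target

**Total step count:** 15
**Longest linear sequence:** 10 steps (1, 2, 4, 5, 6, 7, 8, 13, 14, 15)

**Steps most likely to fail**

1. **Step 13.**
   - Risk: the cycloaddition may stall, because the bond to C1 joins two fully substituted carbons. Self-dimerisation of the o-quinoid lactone, oxygen-to-carbon silyl migration in the alkyne, or erosion of the regioselectivity could then take over.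
   - Fallback: known chemistry, with ring B closed by aldol condensation instead of cycloaddition. It sets out from bromobenzophenone 8 and comes back at naphthol 22.
   - Commercial zingerone is benzylated (BnBr, K2CO3, DMF) to 4-(4-benzyloxy-3-methoxyphenyl)butan-2-one F1.
   - Kinetic deprotonation at the methyl group and silylation (LiN(i-Pr)2, THF, −78 °C; Me3SiCl) give 4-(4-benzyloxy-3-methoxyphenyl)-2-(trimethylsiloxy)but-1-ene F2.
   - Regiocontrolled palladium-catalysed α-arylation of this silyl enol ether with 8 (Pd2(dba)3, P(t-Bu)3, Bu3SnF, toluene, 85 °C) gives 1-[3-benzyloxy-6-(4-benzyloxy-2-methoxybenzoyl)-2,4-dimethoxyphenyl]-4-(4-benzyloxy-3-methoxyphenyl)butan-2-one F3.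
   - KOt-Bu in t-BuOH–THF then lets the enolate of the C2 methylene add to the diaryl ketone carbon C1. Loss of water and tautomerisation give 22, which goes on through step 15.

2. **Step 12.**
   - Risk: proton transfer from the doubly activated ArCH2 group with drift to the allene, C-silylation of the ynolate to a silylketene, or hydrolysis of the siloxyalkyne during purification could drain the material.
   - Fallback: the ynolate is made by Kowalski ester homologation instead of acetylide oxidation. It sets out from bromide 14 and comes back at ynolate 18, and so at 19.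
   - Palladium-catalysed ethoxycarbonylation of 14 (CO 1 atm, PdCl2(PPh3)2, K2CO3, EtOH–THF, 50 °C) gives ethyl 2-(4-benzyloxy-3-methoxyphenyl)acetate F4. The same ester is available from homovanillic acid by esterification and benzylation.
   - F4 is added to preformed LiCHBr2 (CH2Br2, lithium 2,2,6,6-tetramethylpiperidide, THF, −90 °C). LiN(SiMe3)2 then completes the conversion into the lithium enolate of 1,1-dibromo-3-(4-benzyloxy-3-methoxyphenyl)propan-2-one F5.
   - n-BuLi (−78 °C to rt) triggers bromine–lithium exchange and a 1,2-shift of the benzyl group to give 18, which is silylated with TIPSOTf as in step 12.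

3. **Step 6.**
   - Risk: slow transmetalation at the di-ortho-substituted arylpalladium species could let protodebromination, Reformatsky addition to the ketone, or intramolecular C–H arylation onto the neighbouring aryl ring compete.
   - Fallback: a three-carbon handle is installed and then cut back. It sets out from 8 and comes back at keto acid 10.
   - Stille allylation (allyltributylstannane, Pd(PPh3)4, DMF, 100 °C) gives (2-allyl-4-benzyloxy-3,5-dimethoxyphenyl)(4-benzyloxy-2-methoxyphenyl)methanone F6.
   - Lemieux–Johnson cleavage (OsO4 cat., NaIO4, 2,6-lutidine, dioxane–H2O) gives 2-[3-benzyloxy-6-(4-benzyloxy-2-methoxybenzoyl)-2,4-dimethoxyphenyl]acetaldehyde F7.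
   - Pinnick oxidation (NaClO2, NaH2PO4, 2-methyl-2-butene, t-BuOH–H2O) gives 10.

**Further compounds**
F1 | step 13 | 4-(4-benzyloxy-3-methoxyphenyl)butan-2-one | CC(=O)CCc1ccc(OCc2ccccc2)c(OC)c1
F2 | step 13 | 4-(4-benzyloxy-3-methoxyphenyl)-2-(trimethylsiloxy)but-1-ene | C=C(CCc1ccc(OCc2ccccc2)c(OC)c1)O[Si](C)(C)C
F3 | step 13 | 1-[3-benzyloxy-6-(4-benzyloxy-2-methoxybenzoyl)-2,4-dimethoxyphenyl]-4-(4-benzyloxy-3-methoxyphenyl)butan-2-one | COc1cc(CCC(=O)Cc2c(OC)c(OCc3ccccc3)c(OC)cc2C(=O)c2ccc(OCc3ccccc3)cc2OC)ccc1OCc1ccccc1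
F4 | step 12 | ethyl 2-(4-benzyloxy-3-methoxyphenyl)acetate | CCOC(=O)Cc1ccc(OCc2ccccc2)c(OC)c1
F5 | step 12 | lithium enolate of 1,1-dibromo-3-(4-benzyloxy-3-methoxyphenyl)propan-2-one | [Li]OC(Cc1ccc(OCc2ccccc2)c(OC)c1)=C(Br)Br
F6 | step 6 | (2-allyl-4-benzyloxy-3,5-dimethoxyphenyl)(4-benzyloxy-2-methoxyphenyl)methanone | C=CCc1c(OC)c(OCc2ccccc2)c(OC)cc1C(=O)c1ccc(OCc2ccccc2)cc1OC
F7 | step 6 | 2-[3-benzyloxy-6-(4-benzyloxy-2-methoxybenzoyl)-2,4-dimethoxyphenyl]acetaldehyde | O=CCc1c(OC)c(OCc2ccccc2)c(OC)cc1C(=O)c1ccc(OCc2ccccc2)cc1OC
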